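**Retrosynthetic overview**
1. The last bond made is the E-disubstituted C=C next to the quaternary ether carbon. It comes from cross-metathesis of a vinyl tetrahydrofuran–lactone with a furyl skipped (1,4-) diene.
2. Both oxygen rings come from one acyclic hydroxy dienoate. Asymmetric epoxidation of its E-trisubstituted alkene is followed by closure of the tetrahydrofuran ring (5-exo opening by the tertiary alcohol), and the lactone ring closes second (the freed tertiary alcohol attacks the ester).
3. The key C–C bond is C4–C5 of the lactone, made at the alkene stage. A zinc ester homoenolate (nucleophilic β-carbon) is coupled with the trans C–Cl bond of a 1,1-dichloroalkene, and the methyl group goes in second, which fixes the E geometry.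
4. The dichloroalkene comes from a chiral-pool tertiary allylic alcohol, which supplies the quaternary ether stereocentre, by selective ozonolysis and dichloromethylenation.
5. The skipped diene is built by propargylic alkylation of a furylmethyl bromide followed by hydrozirconation–allylation.

Assumption: commercial (R)-(−)-linalool (about 95% ee or better) is used as bought. Material from the minor enantiomer becomes a cis-tetrahydrofuran diastereomer in step 4 and is removed by chromatography.

**Step 1**
Reactants: 1 (R)-(−)-linalool [(3R)-3,7-dimethylocta-1,6-dien-3-ol]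
Product: 2 (5R)-5-ethenyl-5-methyloxolan-2-ol (lactol; both anomers; closed form of (4R)-4-hydroxy-4-methylhex-5-enal)
Conditions: O3 (1.0 equiv, Sudan Red 7B end point), NaHCO3, CH2Cl2–MeOH 5:1, −78 °C; Me2S, −78 °C→rt
Reagents that add atoms: ozone, [O-][O+]=O
Why: Chemoselective ozonolysis (Criegee mechanism): the electron-rich trisubstituted alkene reacts far faster than the vinyl group beside the carbinol carbon, the hydroxy aldehyde closes to the lactol, and the tertiary carbinol stereocentre (R, from the chiral pool) is not touched.

**Step 2**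
Reactants: 2 (5R)-5-ethenyl-5-methyloxolan-2-ol
Product: 3 (3R)-7,7-dichloro-3-methylhepta-1,6-dien-3-ol
Conditions: (EtO)2P(O)CCl3 (2.3 equiv), n-BuLi (2.3 equiv), THF–Et2O, −95 °C; add 2, −95 °C→rt; H2O
Reagents that add atoms: diethyl (trichloromethyl)phosphonate, CCOP(=O)(OCC)C(Cl)(Cl)Cl
Why: Horner–Wadsworth–Emmons-type dichloromethylenation: one equivalent of the lithiated dichloromethylphosphonate deprotonates the lactol and opens it to the alkoxy aldehyde, the second adds to C=O and loses lithium diethyl phosphate on warming, and no stereocentre is formed or disturbed.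

**Step 3 (key step)**
Reactants: 3 (3R)-7,7-dichloro-3-methylhepta-1,6-dien-3-ol; 4 ethyl 3-bromopropanoate
Product: 7 ethyl (4E,8R)-8-hydroxy-4,8-dimethyldeca-4,9-dienoate, via zinc homoenolate 5 (not isolated), via chloroalkene 6 (not isolated)
Conditions: 4, Zn dust, LiCl, THF, 40 °C (gives 5); add to 3, PdCl2(DPEphos) (5 mol%), THF–NMP, 40 °C; then MeZnCl, Pd(P(t-Bu)3)2 (5 mol%), 50 °C, same flask
Reagents that add atoms: methylzinc chloride, C[Zn]Cl
Why: Proposed new method: the ester β-carbon, normally an acceptor site, is made nucleophilic as zinc homoenolate 5 and joined in a Negishi coupling to the equally electrophilic dichlorovinyl carbon of 3; zerovalent palladium inserts only into the less hindered C–Cl bond trans to the chain (the wide-bite-angle DPEphos favours reductive elimination over β-hydride loss), and the remaining cis C–Cl bond of 6 is then methylated with retention by the bulky-phosphine catalyst, which fixes the E alkene that encodes the relative configuration of the two later stereocentres; the closest known reaction types are the trans-selective monoalkylation of 1,1-dichloroalk-1-enes by alkylzinc halides followed by a second substitution, and the palladium-catalysed coupling of zinc ester homoenolates with alkenyl halides.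

**Step 4**
Reactants: 7 ethyl (4E,8R)-8-hydroxy-4,8-dimethyldeca-4,9-dienoate
Product: 10 (5S)-5-[(2R,5R)-5-ethenyl-5-methyloxolan-2-yl]-5-methyloxolan-2-one, via epoxide 8 (not isolated), via hydroxy ester 9 (not isolated)
Conditions: L-fructose-derived Shi ketone (1,2:4,5-di-O-isopropylidene-β-L-erythro-2,3-hexodiulo-2,6-pyranose, 30 mol%), Oxone (2KHSO5·KHSO4·K2SO4), K2CO3, Bu4NHSO4 (cat.), MeCN–dimethoxymethane/aq Na2B4O7–EDTA, 0 °C; extract; camphorsulfonic acid (10 mol%), CH2Cl2, 0 °C→rt
Reagents that add atoms: potassium peroxymonosulfate (active part of Oxone), [K+].[O-]S(=O)(=O)OO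
Why: Shi asymmetric epoxidation: the chiral dioxirane attacks only the trisubstituted alkene and, in the L-series, gives the (S,S)-epoxide 8; acid-triggered 5-exo-tet opening by the tertiary alcohol inverts the CH carbon to R (trans-tetrahydrofuran 9), the C–O bond at the quaternary carbon stays intact (S), and the freed tertiary alcohol lactonises.

**Step 5**
Reactants: 11 furan-3-ylmethanol
Product: 12 3-(bromomethyl)furan
Conditions: PBr3 (0.37 equiv), Et2O, 0 °C; used at once
Reagents that add atoms: phosphorus tribromide, BrP(Br)Br
Why: SN2 bromination of the primary alcohol through its phosphite ester, mild enough for the furan ring.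

**Step 6**
Reactants: 12 3-(bromomethyl)furan; 13 but-2-yne
Product: 15 3-(pent-3-yn-1-yl)furan, via but-2-ynyllithium 14 (not isolated)
Conditions: 13, n-BuLi, TMEDA, THF, −20 °C→0 °C; 12, −78 °C→rt
Reagents that add atoms: none
Why: Propargylic lithiation of but-2-yne followed by SN2 alkylation, in which the reactive furylmethyl bromide is attacked by the CH2 terminus of the propargyl/allenyl anion.

**Step 7**
Reactants: 15 3-(pent-3-yn-1-yl)furan; 16 allyl bromide
Product: 18 3-[(3E)-4-methylhepta-3,6-dien-1-yl]furan, via alkenylzirconocene 17 (not isolated)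
Conditions: Cp2Zr(H)Cl (1.6 equiv), THF, 45 °C; 16, CuCl (10 mol%), 0 °C→rt; minor regioisomer removed on AgNO3-silica
Reagents that add atoms: none
Why: Syn hydrozirconation, equilibrated by the excess hydride to the isomer with zirconium on the methyl-bearing carbon, followed by copper-catalysed allylation with retention, gives the E-trisubstituted alkene of the skipped diene.

**Step 8**
Reactants: 10 (5S)-5-[(2R,5R)-5-ethenyl-5-methyloxolan-2-yl]-5-methyloxolan-2-one; 18 3-[(3E)-4-methylhepta-3,6-dien-1-yl]furan
Product: 19 (5S)-5-{(2R,5R)-5-[(1E,4E)-7-(furan-3-yl)-4-methylhepta-1,4-dien-1-yl]-5-methyloxolan-2-yl}-5-methyloxolan-2-one (target)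
Conditions: second-generation Hoveyda–Grubbs catalyst (7 mol%), 18 (2.5 equiv), 1,4-benzoquinone (15 mol%), CH2Cl2, 40 °C
Reagents that add atoms: none
Why: Olefin cross-metathesis: the fast-reacting allyl terminus of 18 pairs with the hindered, non-dimerising vinyl group of 10, the quaternary neighbour enforces the E alkene, benzoquinone suppresses migration of the skipped diene, and the trisubstituted alkene, furan, lactone and all three stereocentres are untouched.

**Compound list**
1 | (R)-(−)-linalool, (3R)-3,7-dimethylocta-1,6-dien-3-ol | C=C[C@](C)(O)CCC=C(C)C | starting material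
2 | (5R)-5-ethenyl-5-methyloxolan-2-ol (anomer mixture) | C=C[C@@]1(C)CCC(O)O1 | intermediate
3 | (3R)-7,7-dichloro-3-methylhepta-1,6-dien-3-ol | C=C[C@](C)(O)CCC=C(Cl)Cl | intermediate
4 | ethyl 3-bromopropanoate | CCOC(=O)CCBr | starting material
5 | (3-ethoxy-3-oxopropyl)zinc bromide (zinc homoenolate) | CCOC(=O)CC[Zn]Br | intermediate
6 | ethyl (4Z,8R)-4-chloro-8-hydroxy-8-methyldeca-4,9-dienoate | CCOC(=O)CC/C(Cl)=C/CC[C@@](C)(O)C=C | intermediate
7 | ethyl (4E,8R)-8-hydroxy-4,8-dimethyldeca-4,9-dienoate | CCOC(=O)CC/C(C)=C/CC[C@@](C)(O)C=C | intermediate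
8 | ethyl 3-{(2S,3S)-3-[(3R)-3-hydroxy-3-methylpent-4-en-1-yl]-2-methyloxiran-2-yl}propanoate | CCOC(=O)CC[C@]1(C)O[C@H]1CC[C@@](C)(O)C=C | intermediate
9 | ethyl (4S)-4-[(2R,5R)-5-ethenyl-5-methyloxolan-2-yl]-4-hydroxypentanoate | CCOC(=O)CC[C@](C)(O)[C@H]1CC[C@](C)(C=C)O1 | intermediate
10 | (5S)-5-[(2R,5R)-5-ethenyl-5-methyloxolan-2-yl]-5-methyloxolan-2-one | C=C[C@@]1(C)CC[C@H]([C@]2(C)CCC(=O)O2)O1 | intermediate
11 | furan-3-ylmethanol | OCc1ccoc1 | starting material
12 | 3-(bromomethyl)furan | BrCc1ccoc1 | intermediate
13 | but-2-yne | CC#CC | starting material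
14 | but-2-yn-1-yllithium | [Li]CC#CC | intermediate
15 | 3-(pent-3-yn-1-yl)furan | CC#CCCc1ccoc1 | intermediate
16 | allyl bromide (3-bromoprop-1-ene) | C=CCBr | starting material
17 | chloro[(2E)-5-(furan-3-yl)pent-2-en-2-yl]zirconocene | Cl[Zr](C1C=CC=C1)(C1C=CC=C1)/C(C)=C/CCc1ccoc1 | intermediate
18 | 3-[(3E)-4-methylhepta-3,6-dien-1-yl]furan | C=CC/C(C)=C/CCc1ccoc1 | intermediate
19 | (5S)-5-{(2R,5R)-5-[(1E,4E)-7-(furan-3-yl)-4-methylhepta-1,4-dien-1-yl]-5-methyloxolan-2-yl}-5-methyloxolan-2-one | C/C(=C\CCc1ccoc1)C/C=C/[C@@]1(C)CC[C@H]([C@]2(C)CCC(=O)O2)O1 | target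

**Totals**
Total step count: 8.
Longest linear sequence: 5 (steps 1, 2, 3, 4, 8).

**Steps most likely to fail**

Step 3 carries the highest risk. The internally chelated homoenolate may transmetalate slowly. Double alkylation or loss of HCl to an alkyne may compete, and the free tertiary allylic alcohol may be activated by the palladium/zinc couple.
The fallback sets out from 3 and comes back to the route at 7.
- Treating 3 with n-BuLi (3.2 equiv, THF, −78 °C→0 °C; elimination to the chloroalkyne, then Cl/Li exchange) and then MeI gives (3R)-3-methyloct-1-en-6-yn-3-ol F1.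
- Syn hydrozirconation with Cp2Zr(H)Cl (excess, 45 °C, zirconium settling next to the methyl group) and I2 gives (3R,6E)-7-iodo-3-methylocta-1,6-dien-3-ol F2.
- The single C–I bond of F2 is coupled with the same homoenolate 5 (Pd(PPh3)4, THF–NMP) to give 7.
- The alkene geometry then comes from the hydrometalation and not from site-selective oxidative addition.

Step 8 is the next risk. The vinyl group on the quaternary carbon is slow to react, the valuable diene 18 may mostly homodimerise, and the doubly allylic CH2 may allow isomerisation.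
The fallback sets out from 10, uses 17 as generated in step 7, and comes back at 19.
- Metathesis of 10 with a large excess of cheap (Z)-1,4-dichlorobut-2-ene (second-generation Hoveyda–Grubbs catalyst, CH2Cl2, 40 °C) gives (5S)-5-{(2R,5R)-5-[(1E)-3-chloroprop-1-en-1-yl]-5-methyloxolan-2-yl}-5-methyloxolan-2-one F3.
- The skipped diene is then closed by a C(sp2)–C(sp3) bond. Alkenylzirconocene 17 attacks the π-allyl complex formed from F3 and zerovalent palladium (Pd(PPh3)4, THF) at its unhindered CH2 terminus to give 19.

Step 2 is the third risk. The lithiated phosphonate is thermally fragile, while ring opening of the lactolate is slow at low temperature.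
The fallback sets out from 2 and comes back at 3.
- Decarboxylative trichloromethylation at room temperature (Cl3CCO2Na, Cl3CCO2H, DMF) traps the open aldehyde form as (5R)-1,1,1-trichloro-5-methylhept-6-ene-2,5-diol F4.
- Selective acetylation of the secondary alcohol (Ac2O, pyridine, 0 °C) gives (5R)-1,1,1-trichloro-5-hydroxy-5-methylhept-6-en-2-yl acetate F5.
- Zinc dust in THF–AcOH brings about reductive 1,2-elimination to 3.

**Further compounds**
F1 | step 3 | (3R)-3-methyloct-1-en-6-yn-3-ol | C=C[C@](C)(O)CCC#CC
F2 | step 3 | (3R,6E)-7-iodo-3-methylocta-1,6-dien-3-ol | C=C[C@](C)(O)CC/C=C(\C)I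
F3 | step 8 | (5S)-5-{(2R,5R)-5-[(1E)-3-chloroprop-1-en-1-yl]-5-methyloxolan-2-yl}-5-methyloxolan-2-one | ClC/C=C/[C@@]1(C)CC[C@H]([C@]2(C)CCC(=O)O2)O1
F4 | step 2 | (5R)-1,1,1-trichloro-5-methylhept-6-ene-2,5-diol (carbinol epimers) | C=C[C@](C)(O)CCC(O)C(Cl)(Cl)Cl
F5 | step 2 | (5R)-1,1,1-trichloro-5-hydroxy-5-methylhept-6-en-2-yl acetate (epimers) | C=C[C@](C)(O)CCC(OC(C)=O)C(Cl)(Cl)Cl
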